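## Structural features

The target is a benzophenone. One carbonyl carbon joins ring A, a 1,2,3,4-tetrasubstituted benzene, to ring B, the arene of a 2,3-dihydro-1,4-benzodioxine. On four neighbouring carbons ring A carries a phenolic hydroxyl, a formyl group, the diaryl ketone and a prenyl chain, in that order. Ring B carries the ketone ortho to the dioxane oxygen bound to the only stereocentre, an (R)-configured secondary carbon bearing a 2-hydroxypropan-2-yl group; a methyl group sits meta to the ketone and para to that oxygen. With a single stereocentre there is no relative configuration to control, but the absolute configuration must be set next to a tertiary alcohol. The fragile groups are the o-hydroxy aldehyde, the acid-sensitive prenyl alkene, the tertiary alcohol, and the electron-rich phenol para to a benzylic–allylic methylene. The real difficulty is the contiguous substitution of ring A around a ketone that is ortho-substituted on both sides. The key step exploits the fact that the formyl and ketone carbons sit on adjacent ring A carbons with the hydroxyl on the next one. Both carbonyl carbons can therefore be tied through one ether oxygen into a 1-aryl-1,3-dihydroisobenzofuran-4-ol. A furan–alkyne cycloisomerisation builds exactly this bicycle, the furan supplying four ring A carbons (including the prenyl-bearing one) and its oxygen as the phenol.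

## Logic of the disconnections

23 to 22: the O–Si bond of the tertiary alcohol is cut. The silyl ether keeps this alcohol silent in the organolithium steps, the etherification and the benzylic oxidation. Its removal must spare the aldehyde and the alkene, so it is placed last and done with buffered fluoride.

22 to 21: the aldehyde is traced to a primary benzylic alcohol. A hydroxymethyl group ortho to the aroyl group is the open form of a cyclic ether. The forward oxidation must be selective for this alcohol beside a free phenol.

21 to 20 to 18 (through 19): the ketone carbon is reconnected to the hydroxymethyl oxygen, so both carbonyls become one five-membered ether with a C–H at the diarylmethine carbon. This removes the hindered ketone and the aldehyde from every earlier step. The forward step needs hydride abstraction at that C–H only. Ring A is therefore made electron-poor as its acetate (18 from 17), and the acetate is taken off (20 to 21) before the alcohol is oxidised, because an aryl ester next to a free primary alcohol can shift.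

17 to 16: three bonds are cut at once, namely the ring A bond between the two fusion carbons, the bond between the phenol carbon and its CH neighbour, and the phenol C–O bond. Ring A and the dihydrofuran ring disappear and the tetrasubstituted arene becomes a 2,3-disubstituted furan tethered to a terminal alkyne. The forward step must open the arene oxide in one sense only and must let the furan, not the prenyl alkene or ring B, attack the alkyne.

16 to 14 and 15: the propargylic O–CH2 bond is cut. This is a plain etherification, provided the tertiary alcohol is masked.

14 to 11 and 12: the furan C3–CH2 bond is cut. The bromine at C3 first directs metalation to C2 and then serves as the handle for the prenyl group. The forward step needs a 3-metallofuran that does not rearrange, and attack at the primary terminus of the allylic bromide. The carbinol is carried as its alkoxide, so no silyl group is put on and taken off.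

11 to 9 and 8: the bond from the carbinol carbon to furan C2 is cut, which divides the molecule into a ring B aldehyde and a four-carbon furan. The configuration at the carbinol carbon is irrelevant because it becomes the ketone carbon.

8 to 7: the O–Si bond is cut (protection only).

7 to 5 and 3 (through 6): both dioxane C–O bonds are cut, the O–CH2 bond as an alkylation and the O–CH bond as an epoxide opening with inversion. The stereocentre is thereby traced to an epoxide made by asymmetric epoxidation. An unsymmetrical catechol without further differentiation would give both dioxane regioisomers, so the catechol carries the formyl group from the start. The forward step needs the phenoxide meta to the formyl group to be alkylated first and the ortho phenoxide to attack the secondary epoxide carbon.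

5 to 4 and 3 to 1 (through 2): an O–CH3 bond, the S–O bond and the epoxide C–O bonds are cut, which leaves two catalogue compounds.

## Other disconnections considered

Alternative 1: The cut is the bond between ring B and the dioxane oxygen next to the ketone-bearing carbon, traced to a diaryl ketone. In the forward sense the anthrone A1 (benzyl ether on ring B, pivalate on ring A) would undergo Baeyer–Villiger oxidation with CF3CO3H, with ring B migrating to oxygen, to give the seven-membered lactone A2.
- In favour: all carbons of both arenes and both bridging carbons are present from a cheap hydroxyanthraquinone-derived tricycle, no precious metal is needed, and the more electron-rich ring B should be the migrating group.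
- Against: after the key step almost everything remains. The bridging methylene must be oxidised to the ketone, the lactone carbonyl reduced to the aldehyde level, the prenyl group placed on ring A without a handle, and the dioxane with its stereocentre built on the freed catechol. Mechanistically, anthrone–anthranol tautomerism and peracid oxidation at the methylene compete with the sluggish oxygen insertion into a ketone flanked by two peri substituents.
- Comparison: it is the better plan on one point, since the ring B oxygen pattern arises without selective alkylation of a catechol. It is weaker on structure (no C–C bond, ring or stereocentre is formed in the key step) and on step economy, whereas the chosen plan writes all four ring A substituents in one step.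

Alternative 2: Both aryl–carbonyl bonds are cut. The ring A iodide A3, carbon monoxide and the ring B boronic acid A4 would be joined by the divalent palladium precatalyst [PdCl2(IPr)(3-chloropyridine)] to the protected target A5.
- In favour: it is the most convergent plan, the ketone appears at its final oxidation state, and the bulky carbene ligand is the known answer for carbonylative coupling of iodides substituted at both ortho positions. The endgame would be only acetal and methoxymethyl ether hydrolysis.
- Against: A3 is itself the contiguously tetrasubstituted arene, so the regiochemical problem of ring A is displaced rather than solved. Direct biaryl coupling without carbon monoxide uptake and protodeboronation of the ortho-alkoxy boronic acid A4 compete at a crowded acylpalladium centre. The final acid treatment meets the prenyl alkene and the tertiary alcohol.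
- Comparison: on convergence and redox economy it is better than the chosen plan, and it needs no protection of the tertiary alcohol. On ring A it is weaker, because the substitution pattern would come from classical aromatic chemistry with uncertain regiocontrol, and the overall step count is unlikely to be lower once A3 is made.

Alternative 3: The cut is the O–C bond at the stereocentre. Pd2(dba)3 (zerovalent palladium) with the C2-symmetric diaminocyclohexane bis(2-diphenylphosphinobenzamide) ligand would ionise the allylic carbonate A6. The neighbouring phenol would attack the internal allyl terminus to give the bromo benzodioxane A7, which is (S) by the sequence rule and has the same spatial arrangement as the target centre.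
- In favour: the stereocentre is set by catalysis, both alkene isomers of A6 converge through the same allyl complex, and the bromine of A7 is a handle for lithiation or formylation.
- Against: the isopropenyl group must later be hydrated to the tertiary alcohol and the bromide converted to the aldehyde. Making A6 needs the same differentiation of two neighbouring phenolic oxygens. Attack at the more substituted terminus of a 2-methylallyl unit with high enantioselectivity is less secure than for the parent vinyl case.
- Comparison: it is the equal of the chosen plan on enantiocontrol (catalytic in both) and better in that either ligand enantiomer is available and the alkene geometry need not be controlled. It is weaker on step economy by about two steps, since the epoxide route delivers the tertiary alcohol and the aldehyde directly. It concerns ring B only and could feed the chosen key step rather than replace it.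

Key step: step 8

Assumption: 4 (2-hydroxy-3-methoxy-5-methylbenzaldehyde) is taken as a catalogue compound; the carbinol carbon made in step 5 is carried as both epimers because it ends as the ketone carbon.

In the names below, ArB stands for the (3R)-7-methyl-3-[2-(triethylsilyloxy)propan-2-yl]-2,3-dihydro-1,4-benzodioxin-5-yl group.

Step 1
Reactants: 1 prenol (3-methylbut-2-en-1-ol)
Product: 3 (S)-(3,3-dimethyloxiran-2-yl)methyl 4-methylbenzenesulfonate, via epoxy alcohol 2 (not isolated)
Conditions: Ti(OiPr)4 (5 mol %), L-(+)-diisopropyl tartrate (7 mol %), t-BuOOH, 4 Å MS, CH2Cl2, −20 °C; then P(OMe)3; then TsCl, Et3N, DMAP (cat.), −20 → 0 °C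
Reagents that add atoms: tert-butyl hydroperoxide CC(C)(C)OO; 4-methylbenzenesulfonyl chloride Cc1ccc(cc1)S(Cl)(=O)=O
Why: Sharpless asymmetric epoxidation of an allylic alcohol; with the L-(+)-tartrate the oxidant reaches the face that gives the (S)-epoxy alcohol, which sets the only stereocentre of the route. The small, water-soluble 2 is sulfonylated in the same flask, and the sulfonate makes the primary carbon the electrophile for step 3.

Step 2
Reactants: 4 2-hydroxy-3-methoxy-5-methylbenzaldehyde
Product: 5 2,3-dihydroxy-5-methylbenzaldehyde
Conditions: BBr3, CH2Cl2, −78 → 0 °C; H2O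
Reagents that add atoms: none
Why: Lewis-acid cleavage of an aryl methyl ether; the aldehyde is untouched at low temperature and the product is a catechol whose two hydroxyls are differentiated by the ortho formyl group.

Step 3
Reactants: 5 2,3-dihydroxy-5-methylbenzaldehyde; 3 (S)-(3,3-dimethyloxiran-2-yl)methyl 4-methylbenzenesulfonate
Product: 7 (3R)-3-(2-hydroxypropan-2-yl)-7-methyl-2,3-dihydro-1,4-benzodioxine-5-carbaldehyde, via aryl glycidyl ether 6 (not isolated)
Conditions: NaH (2.2 equiv), DMSO, rt; then 3 (1.0 equiv), rt → 70 °C; aq. NH4Cl
Reagents that add atoms: none
Why: In the dianion the oxide ortho to the formyl group is delocalised into the carbonyl and is the weaker nucleophile, so the sulfonate is displaced by the meta oxide (known dianion 3-O-alkylation of 2,3-dihydroxybenzaldehydes). The remaining ortho phenoxide then opens the epoxide at its secondary carbon in a 6-exo closure, the 7-endo path requiring attack at the tertiary carbon. The opening goes with inversion, so the (S) epoxide becomes the (R) dioxane centre and the tertiary alcohol is released.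

Step 4
Reactants: 7 (3R)-3-(2-hydroxypropan-2-yl)-7-methyl-2,3-dihydro-1,4-benzodioxine-5-carbaldehyde
Product: 8 (3R)-7-methyl-3-[2-(triethylsilyloxy)propan-2-yl]-2,3-dihydro-1,4-benzodioxine-5-carbaldehyde (ArB–CHO)
Conditions: Et3SiOTf, 2,6-lutidine, CH2Cl2, −78 → 0 °C
Reagents that add atoms: triethylsilyl trifluoromethanesulfonate CC[Si](CC)(CC)OS(=O)(=O)C(F)(F)F
Why: Silylation of a hindered tertiary alcohol with a silyl triflate and a hindered pyridine base; the ether keeps the alcohol out of the organolithium steps 5 and 6, the etherification of step 7 and the cation chemistry of step 10.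

Step 5
Reactants: 9 3-bromofuran; 8 ArB–CHO
Product: 11 (3-bromofuran-2-yl)(ArB)methanol (both carbinol epimers), via 3-bromo-2-furyllithium 10 (not isolated)
Conditions: LDA, THF, −78 °C; then 8, −78 °C; aq. NH4Cl
Reagents that add atoms: none
Why: Directed deprotonation: LDA removes the C2 proton of 9, which is flanked by the ring oxygen and bromine, and at −78 °C the lithio species does not scramble; 1,2-addition to the non-enolisable aldehyde follows. The new carbinol centre forms without control, which is acceptable because it becomes the ketone carbon.

Step 6
Reactants: 11 (3-bromofuran-2-yl)(ArB)methanol; 12 prenyl bromide (1-bromo-3-methylbut-2-ene)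
Product: 14 [3-(3-methylbut-2-enyl)furan-2-yl](ArB)methanol, via dilithio species 13 (not isolated)
Conditions: n-BuLi (2.1 equiv), THF, −78 °C; CuBr·SMe2 (1.0 equiv), −78 → −40 °C; 12, −78 → 0 °C; aq. NH4Cl
Reagents that add atoms: none
Why: The first equivalent of n-BuLi forms the lithium alkoxide and the second effects bromine–lithium exchange, so no protecting group is needed on the carbinol. Transmetalation to copper and allylic substitution at the primary carbon of 12 follow the known prenylation of aryl- and heteroaryllithiums through their organocopper derivatives, attack at the tertiary terminus being sterically disfavoured.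

Step 7
Reactants: 14 [3-(3-methylbut-2-enyl)furan-2-yl](ArB)methanol; 15 propargyl bromide (3-bromoprop-1-yne)
Product: 16 2-[(ArB)(prop-2-ynyloxy)methyl]-3-(3-methylbut-2-enyl)furan
Conditions: NaH, Bu4NI (cat.), THF/DMF, 0 °C → rt
Reagents that add atoms: none
Why: Williamson ether synthesis on the sodium alkoxide of the secondary carbinol with a reactive propargylic bromide; the tertiary alcohol is silylated and cannot compete, and the low temperature avoids isomerisation of the propargyl ether to an allenyl ether.

Step 8
Reactants: 16 2-[(ArB)(prop-2-ynyloxy)methyl]-3-(3-methylbut-2-enyl)furan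
Product: 17 1-(ArB)-7-(3-methylbut-2-enyl)-1,3-dihydroisobenzofuran-4-ol (both epimers at C1)
Conditions: Ph3PAuNTf2 (5 mol %), CH2Cl2, rt
Reagents that add atoms: none
Why: The cationic monovalent gold complex activates the terminal alkyne and the furan C2=C3 bond attacks its internal carbon, which closes the dihydrofuran ring in the 5-exo-dig mode and gives a cyclopropyl gold carbene with the carbene at the former alkyne terminus. Cleavage of the furan C2–O bond and of one cyclopropane bond opens this to a vinyl gold carbene carrying an aldehyde (an aldehyde, not a ketone, because furan C5 bears hydrogen), whose carbonyl oxygen adds to the carbene carbon to give an oxepine and release the catalyst. Ring A closes by the 6π electrocyclisation of the oxepine to the arene oxide, which makes the bond between the alkyne terminus and furan C5; opening of the arene oxide and loss of a proton give the phenol. The closest known reaction type is the gold-catalysed furan–yne phenol synthesis of 4-hydroxy-1,3-dihydroisobenzofurans and 4-hydroxyisoindolines from furfuryl propargyl ethers and amides, including substrates branched at the furfuryl carbon. No stereocentre is created; the diarylmethine carbon stays an epimer mixture and the dioxane centre is remote. The regioselectivity needed is cleavage of the epoxide C–O bond at the former furan C5, favoured because the resulting cation is delocalised onto the prenyl-bearing carbon and the OCH2-bearing fusion carbon, whereas the other opening reaches only one alkyl-substituted position; the hydroxyl therefore stays on the former alkyne terminus. The chemoselectivity needed is furan over prenyl alkene and over ring B as the nucleophile, secured by the three-atom tether (five-membered closure for the furan, an eight-membered ring for the alkene) and by the much higher nucleophilicity of a 2,3-dialkylfuran than of the benzodioxane arene. The branched tether carbon favours closure and the silyl ether keeps the tertiary alcohol from adding to the activated alkyne.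

Step 9
Reactants: 17 1-(ArB)-7-(3-methylbut-2-enyl)-1,3-dihydroisobenzofuran-4-ol
Product: 18 1-(ArB)-7-(3-methylbut-2-enyl)-1,3-dihydroisobenzofuran-4-yl acetate
Conditions: Ac2O, Et3N, DMAP (cat.), CH2Cl2, 0 °C → rt
Reagents that add atoms: acetic anhydride CC(=O)OC(C)=O
Why: Acylation of a phenol; the acetate lowers the electron density of ring A so that the prenyl methylene para to the oxygen and the OCH2 group ortho to it are not attacked in step 10.

Step 10
Reactants: 18 1-(ArB)-7-(3-methylbut-2-enyl)-1,3-dihydroisobenzofuran-4-yl acetate
Product: 20 2-(hydroxymethyl)-3-[(ArB)carbonyl]-4-(3-methylbut-2-enyl)phenyl acetate, via cyclic hemiketal 19 (not isolated)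
Conditions: DDQ (1.3 equiv), CH2Cl2/pH 7 phosphate buffer (10:1), 0 °C → rt
Reagents that add atoms: water O
Why: DDQ abstracts hydride from the diarylmethine C–H, the one position whose cation is stabilised by the ether oxygen, by ring A and by the ortho-alkoxy-substituted ring B; water captures the oxocarbenium ion as hemiketal 19, which opens to the hydroxymethyl ketone. This is the known DDQ oxidation of benzylic ethers (as in p-methoxybenzyl ether cleavage and isochroman or phthalan oxidation), and the buffer keeps the hemiketal from ionising again. Partial ring closure to 19 or a shift of the acetyl group to the neighbouring primary hydroxyl would not matter, since step 11 removes the ester from either oxygen.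

Step 11
Reactants: 20 2-(hydroxymethyl)-3-[(ArB)carbonyl]-4-(3-methylbut-2-enyl)phenyl acetate
Product: 21 [3-hydroxy-2-(hydroxymethyl)-6-(3-methylbut-2-enyl)phenyl](ArB)methanone
Conditions: K2CO3, MeOH, 0 °C → rt
Reagents that add atoms: none
Why: Base-catalysed transesterification; methanolysis removes the acetyl group wherever it sits, which is why deacetylation precedes the alcohol oxidation. The tertiary silyl ether and the diaryl ketone are inert to K2CO3 in methanol.

Step 12
Reactants: 21 [3-hydroxy-2-(hydroxymethyl)-6-(3-methylbut-2-enyl)phenyl](ArB)methanone
Product: 22 6-hydroxy-2-[(ArB)carbonyl]-3-(3-methylbut-2-enyl)benzaldehyde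
Conditions: MnO2 (activated, excess), CH2Cl2, rt
Reagents that add atoms: none
Why: Heterogeneous MnO2 oxidation, selective for benzylic primary alcohols, converts the o-hydroxybenzyl alcohol into the salicylaldehyde and stops there; any cyclic hemiketal form of 21 is drained through the open hydroxy ketone, and the tertiary hemiketal cannot be over-oxidised.

Step 13
Reactants: 22 6-hydroxy-2-[(ArB)carbonyl]-3-(3-methylbut-2-enyl)benzaldehyde
Product: 23 6-hydroxy-2-{[(3R)-3-(2-hydroxypropan-2-yl)-7-methyl-2,3-dihydro-1,4-benzodioxin-5-yl]carbonyl}-3-(3-methylbut-2-enyl)benzaldehyde (CNP0373866.1)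
Conditions: HF·pyridine, pyridine, THF, 0 °C → rt
Reagents that add atoms: none
Why: Fluoride cleavage of a silyl ether under buffered conditions that spare the aldehyde, the ketone, the prenyl alkene and the tertiary alcohol; the stereocentre is not involved.

## Compound list

1 | prenol (3-methylbut-2-en-1-ol) | CC(C)=CCO | starting material
2 | (S)-(3,3-dimethyloxiran-2-yl)methanol | CC1(C)O[C@H]1CO | intermediate (not isolated)
3 | (S)-(3,3-dimethyloxiran-2-yl)methyl 4-methylbenzenesulfonate | CC1(C)O[C@H]1COS(=O)(=O)c1ccc(C)cc1 | intermediate
4 | 2-hydroxy-3-methoxy-5-methylbenzaldehyde | COc1cc(C)cc(C=O)c1O | starting material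
5 | 2,3-dihydroxy-5-methylbenzaldehyde | Cc1cc(O)c(O)c(C=O)c1 | intermediate
6 | 3-{[(2S)-3,3-dimethyloxiran-2-yl]methoxy}-2-hydroxy-5-methylbenzaldehyde (as its sodium phenoxide) | Cc1cc(OC[C@@H]2OC2(C)C)c(O)c(C=O)c1 | intermediate (not isolated)
7 | (3R)-3-(2-hydroxypropan-2-yl)-7-methyl-2,3-dihydro-1,4-benzodioxine-5-carbaldehyde | O=Cc1cc(C)cc2c1O[C@@H](C(C)(C)O)CO2 | intermediate
8 | (3R)-7-methyl-3-[2-(triethylsilyloxy)propan-2-yl]-2,3-dihydro-1,4-benzodioxine-5-carbaldehyde | O=Cc1cc(C)cc2c1O[C@@H](C(C)(C)O[Si](CC)(CC)CC)CO2 | intermediate
9 | 3-bromofuran | Brc1ccoc1 | starting material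
10 | 3-bromo-2-furyllithium | [Li]c1occc1Br | intermediate (not isolated)
11 | (3-bromofuran-2-yl)(ArB)methanol, both carbinol epimers | OC(c1occc1Br)c1cc(C)cc2c1O[C@@H](C(C)(C)O[Si](CC)(CC)CC)CO2 | intermediate
12 | prenyl bromide (1-bromo-3-methylbut-2-ene) | CC(C)=CCBr | starting material
13 | lithium alkoxide of (3-lithiofuran-2-yl)(ArB)methanol | [Li]OC(c1occc1[Li])c1cc(C)cc2c1O[C@@H](C(C)(C)O[Si](CC)(CC)CC)CO2 | intermediate (not isolated)
14 | [3-(3-methylbut-2-enyl)furan-2-yl](ArB)methanol, both carbinol epimers | CC(C)=CCc1ccoc1C(O)c1cc(C)cc2c1O[C@@H](C(C)(C)O[Si](CC)(CC)CC)CO2 | intermediate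
15 | propargyl bromide (3-bromoprop-1-yne) | C#CCBr | starting material
16 | 2-[(ArB)(prop-2-ynyloxy)methyl]-3-(3-methylbut-2-enyl)furan, both epimers | C#CCOC(c1occc1CC=C(C)C)c1cc(C)cc2c1O[C@@H](C(C)(C)O[Si](CC)(CC)CC)CO2 | intermediate
17 | 1-(ArB)-7-(3-methylbut-2-enyl)-1,3-dihydroisobenzofuran-4-ol, both C1 epimers | CC(C)=CCc1ccc(O)c2c1C(c1cc(C)cc3c1O[C@@H](C(C)(C)O[Si](CC)(CC)CC)CO3)OC2 | intermediate
18 | 1-(ArB)-7-(3-methylbut-2-enyl)-1,3-dihydroisobenzofuran-4-yl acetate, both C1 epimers | CC(C)=CCc1ccc(OC(C)=O)c2c1C(c1cc(C)cc3c1O[C@@H](C(C)(C)O[Si](CC)(CC)CC)CO3)OC2 | intermediate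
19 | 1-(ArB)-1-hydroxy-7-(3-methylbut-2-enyl)-1,3-dihydroisobenzofuran-4-yl acetate | CC(C)=CCc1ccc(OC(C)=O)c2c1C(O)(c1cc(C)cc3c1O[C@@H](C(C)(C)O[Si](CC)(CC)CC)CO3)OC2 | intermediate (not isolated)
20 | 2-(hydroxymethyl)-3-[(ArB)carbonyl]-4-(3-methylbut-2-enyl)phenyl acetate | CC(C)=CCc1ccc(OC(C)=O)c(CO)c1C(=O)c1cc(C)cc2c1O[C@@H](C(C)(C)O[Si](CC)(CC)CC)CO2 | intermediate
21 | [3-hydroxy-2-(hydroxymethyl)-6-(3-methylbut-2-enyl)phenyl](ArB)methanone | CC(C)=CCc1ccc(O)c(CO)c1C(=O)c1cc(C)cc2c1O[C@@H](C(C)(C)O[Si](CC)(CC)CC)CO2 | intermediate
22 | 6-hydroxy-2-[(ArB)carbonyl]-3-(3-methylbut-2-enyl)benzaldehyde | CC(C)=CCc1ccc(O)c(C=O)c1C(=O)c1cc(C)cc2c1O[C@@H](C(C)(C)O[Si](CC)(CC)CC)CO2 | intermediate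
23 | 6-hydroxy-2-{[(3R)-3-(2-hydroxypropan-2-yl)-7-methyl-2,3-dihydro-1,4-benzodioxin-5-yl]carbonyl}-3-(3-methylbut-2-enyl)benzaldehyde | CC(C)=CCc1ccc(O)c(C=O)c1C(=O)c1cc(C)cc2c1O[C@@H](C(C)(C)O)CO2 | target

## Step count and least certain steps

Total step count: 13. Longest linear sequence: 12 steps (steps 2 to 13 from 4; the same length from 1 through steps 1 and 3 to 13).

Step 8 (key step).
- What may go wrong: opening of the arene oxide in the other sense, which would move the hydroxyl one carbon along ring A. The preference rests only on the difference between two and one alkyl-stabilised cation positions, because furan C5 is unsubstituted. The catalyst may also be diverted by attack of the electron-rich ring B on the activated alkyne, or by side paths of the aldehyde-bearing carbene. A change of ligand on gold is the first adjustment but does not change the approach.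
- Fallback (sets out from 8, comes back at 23): ring A is made as an aryllithium and added to 8.
  - Commercial 2-bromo-6-hydroxybenzaldehyde is iodinated para to the hydroxyl (NIS, cat. TsOH, MeCN) to 2-bromo-6-hydroxy-3-iodobenzaldehyde F1.
  - F1 is reduced (NaBH4, MeOH) to 3-bromo-2-(hydroxymethyl)-4-iodophenol F2 and silylated (t-BuMe2SiCl, imidazole, DMF) to the bis(tert-butyldimethylsilyl) ether F3.
  - Stille coupling at the iodide (tributyl(3-methylbut-2-enyl)stannane, Pd(PPh3)4, DMF, 80 °C) gives the prenylated aryl bromide F4.
  - Bromine–lithium exchange (t-BuLi, Et2O, −78 °C) and addition to 8 give the diaryl carbinol F5, which Dess–Martin periodinane oxidises to the ketone F6.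
  - Bu4NF in THF removes all three silyl groups to give the hydroxymethyl benzophenone triol F7, and MnO2 oxidation of F7 gives 23.

Step 10.
- What may go wrong: loss of a proton from the diaryl oxocarbenium ion to give the isobenzofuran, which the quinone then consumes by cycloaddition or further oxidation before water intercepts the cation. Hydride abstraction at the prenyl methylene is a second possibility if the acetate does not deactivate ring A enough.
- Fallback (sets out from 18, comes back at 22): the isobenzofuran is made on purpose and cleaved.
  - Dehydrogenation of 18 under anhydrous conditions (p-chloranil, toluene, 80 °C) gives the 1-arylisobenzofuran acetate F8.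
  - F8 is taken without isolation into a singlet-oxygen [4+2] cycloaddition and reductive work-up (O2, methylene blue, visible light, CH2Cl2, −78 °C; then Me2S) to give the keto aldehyde acetate F9.
  - K2CO3 in MeOH converts F9 into 22.
  - Isobenzofurans are among the fastest acceptors of singlet oxygen, so brief irradiation at low temperature should leave the prenyl alkene alone.

Step 6.
- What may go wrong: migration of lithium from C3 to the free C5 position of the furan by proton transfer before transmetalation, and allylic transposition (attack at the tertiary terminus of 12) during the copper-mediated coupling.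
- Fallback (sets out from 11, comes back at 14): no organolithium and no allylic ambiguity.
  - Suzuki–Miyaura coupling of 11 with allylboronic acid pinacol ester (Pd(PPh3)4, CsF, THF, 65 °C) gives (3-allylfuran-2-yl)(ArB)methanol F10.
  - Cross-metathesis of F10 with excess 2-methylbut-2-ene (second-generation Grubbs catalyst, CH2Cl2, 40 °C) turns the allyl group into the prenyl group of 14.

Step 3.
- What may go wrong: loss of regiocontrol in the first O-alkylation, with the ortho-formyl phenoxide competing for the sulfonate, which would place the stereocentre on the wrong dioxane oxygen. The epoxide opening next to a fully substituted carbon may also be slow.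
- Fallback (sets out from 4, comes back at 7): the order of the two C–O bonds is enforced by a protecting group.
  - 4 is mesylated (MsCl, Et3N, CH2Cl2) to 2-formyl-6-methoxy-4-methylphenyl methanesulfonate F11 and demethylated (BBr3, CH2Cl2) to 2-formyl-6-hydroxy-4-methylphenyl methanesulfonate F12.
  - The only free phenol of F12 is alkylated with 3 (K2CO3, DMF) to 2-{[(2S)-3,3-dimethyloxiran-2-yl]methoxy}-6-formyl-4-methylphenyl methanesulfonate F13.
  - Cleavage of the activated aryl sulfonate (K2CO3, MeOH, 50 °C) frees the ortho phenoxide, which closes the dioxane onto the epoxide to give 7.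

## Further compounds

F1 | step 8 | 2-bromo-6-hydroxy-3-iodobenzaldehyde | O=Cc1c(O)ccc(I)c1Br
F2 | step 8 | 3-bromo-2-(hydroxymethyl)-4-iodophenol | OCc1c(O)ccc(I)c1Br
F3 | step 8 | {[2-bromo-6-(tert-butyldimethylsilyloxy)-3-iodophenyl]methoxy}(tert-butyl)dimethylsilane | CC(C)(C)[Si](C)(C)OCc1c(O[Si](C)(C)C(C)(C)C)ccc(I)c1Br
F4 | step 8 | {[2-bromo-6-(tert-butyldimethylsilyloxy)-3-(3-methylbut-2-enyl)phenyl]methoxy}(tert-butyl)dimethylsilane | CC(C)=CCc1ccc(O[Si](C)(C)C(C)(C)C)c(CO[Si](C)(C)C(C)(C)C)c1Br
F5 | step 8 | [3-(tert-butyldimethylsilyloxy)-2-(tert-butyldimethylsilyloxymethyl)-6-(3-methylbut-2-enyl)phenyl](ArB)methanol | CC(C)=CCc1ccc(O[Si](C)(C)C(C)(C)C)c(CO[Si](C)(C)C(C)(C)C)c1C(O)c1cc(C)cc2c1O[C@@H](C(C)(C)O[Si](CC)(CC)CC)CO2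
F6 | step 8 | [3-(tert-butyldimethylsilyloxy)-2-(tert-butyldimethylsilyloxymethyl)-6-(3-methylbut-2-enyl)phenyl](ArB)methanone | CC(C)=CCc1ccc(O[Si](C)(C)C(C)(C)C)c(CO[Si](C)(C)C(C)(C)C)c1C(=O)c1cc(C)cc2c1O[C@@H](C(C)(C)O[Si](CC)(CC)CC)CO2
F7 | step 8 | [3-hydroxy-2-(hydroxymethyl)-6-(3-methylbut-2-enyl)phenyl][(3R)-3-(2-hydroxypropan-2-yl)-7-methyl-2,3-dihydro-1,4-benzodioxin-5-yl]methanone | CC(C)=CCc1ccc(O)c(CO)c1C(=O)c1cc(C)cc2c1O[C@@H](C(C)(C)O)CO2
F8 | step 10 | 1-(ArB)-7-(3-methylbut-2-enyl)isobenzofuran-4-yl acetate | CC(C)=CCc1ccc(OC(C)=O)c2coc(-c3cc(C)cc4c3O[C@@H](C(C)(C)O[Si](CC)(CC)CC)CO4)c12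
F9 | step 10 | 2-formyl-3-[(ArB)carbonyl]-4-(3-methylbut-2-enyl)phenyl acetate | CC(C)=CCc1ccc(OC(C)=O)c(C=O)c1C(=O)c1cc(C)cc2c1O[C@@H](C(C)(C)O[Si](CC)(CC)CC)CO2
F10 | step 6 | (3-allylfuran-2-yl)(ArB)methanol | OC(c1occc1CC=C)c1cc(C)cc2c1O[C@@H](C(C)(C)O[Si](CC)(CC)CC)CO2
F11 | step 3 | 2-formyl-6-methoxy-4-methylphenyl methanesulfonate | COc1cc(C)cc(C=O)c1OS(C)(=O)=O
F12 | step 3 | 2-formyl-6-hydroxy-4-methylphenyl methanesulfonate | Cc1cc(O)c(OS(C)(=O)=O)c(C=O)c1
F13 | step 3 | 2-{[(2S)-3,3-dimethyloxiran-2-yl]methoxy}-6-formyl-4-methylphenyl methanesulfonate | Cc1cc(OC[C@@H]2OC2(C)C)c(OS(C)(=O)=O)c(C=O)c1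
A1 | alternative 1 | 8-(benzyloxy)-6-methyl-9-oxo-9,10-dihydroanthracen-1-yl 2,2-dimethylpropanoate | O=C1c2c(OCc3ccccc3)cc(C)cc2Cc2cccc(OC(=O)C(C)(C)C)c12
A2 | alternative 1 | 4-(benzyloxy)-2-methyl-6-oxo-6,11-dihydrodibenzo[b,e]oxepin-7-yl 2,2-dimethylpropanoate | O=C1Oc2c(OCc3ccccc3)cc(C)cc2Cc2cccc(OC(=O)C(C)(C)C)c12
A3 | alternative 2 | 2-(dimethoxymethyl)-3-iodo-1-(methoxymethoxy)-4-(3-methylbut-2-enyl)benzene | CC(C)=CCc1ccc(OCOC)c(C(OC)OC)c1I
A4 | alternative 2 | [(3R)-3-(2-hydroxypropan-2-yl)-7-methyl-2,3-dihydro-1,4-benzodioxin-5-yl]boronic acid | OB(O)c1cc(C)cc2c1O[C@@H](C(C)(C)O)CO2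
A5 | alternative 2 | [2-(dimethoxymethyl)-3-(methoxymethoxy)-6-(3-methylbut-2-enyl)phenyl][(3R)-3-(2-hydroxypropan-2-yl)-7-methyl-2,3-dihydro-1,4-benzodioxin-5-yl]methanone | CC(C)=CCc1ccc(OCOC)c(C(OC)OC)c1C(=O)c1cc(C)cc2c1O[C@@H](C(C)(C)O)CO2
A6 | alternative 3 | 4-(3-bromo-2-hydroxy-5-methylphenoxy)-2-methylbut-2-enyl methyl carbonate (either alkene geometry) | COC(=O)OCC(C)=CCOc1cc(C)cc(Br)c1O
A7 | alternative 3 | (2S)-8-bromo-6-methyl-2-(prop-1-en-2-yl)-2,3-dihydro-1,4-benzodioxine | Brc1cc(C)cc2c1O[C@@H](C(C)=C)CO2
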